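(Its constants are those of an exercise.)

Amounts of target and side product, counted at the end of the run, are what you compare here, between a hot flask and a cooler one.

    substrate → side product (k1 = 0.0013 s⁻¹, Ea1 = 113 kJ mol⁻¹)
    target → over-reaction product (k2 = 8.4 × 10⁻⁶ s⁻¹, Ea2 = 109 kJ mol⁻¹)
    2 substrate → homo dimer (k3 = 0.012 M⁻¹ s⁻¹, Ea3 = 74.0 kJ mol⁻¹)
    substrate → target (k4 = 0.0052 s⁻¹, Ea4 = 98.0 kJ mol⁻¹)
    (constants at 80 °C)

common to all: substrate 0.50 M; time 2.0 min

|  | temperature |
|---|---|
| east | 110 °C |
| west | 80 °C |

- the flask with the highest share of target in all that became target or side product ("all alike" if they lie within 1.5 percentage points) (east / west / all alike)
- share of target in all that became target or side product, east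
- share of target in all that became target or side product, west

- percent here means substrate units held: one homo dimer counts as two
- a doubled species enters its step squared and goes two at a time
- at 80 °C the constants are as listed, elsewhere as the activation energies make them
- the share counts what is present at the end, not what went on to other products

Target and side product both form first order from the same substrate. At each moment they therefore gain in the ratio of their constants, and the dimer step, by thinning the substrate, thins both gains alike. West has the listed constants:

  target constant / (target constant + side constant), west = 80.0%

East needs its constants from the activation energies:

  side constant, east = 0.0265 s⁻¹
  target constant, east = 0.0709 s⁻¹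
  same fraction, east = 72.8%

Call this fraction east's branch share: of the substrate leaving by the two first-order steps, the part that becomes target. Its ratio form is the selectivity factor.

Next, count turnovers of the over-reaction, the constant times the time:

  over-reaction constant, east = 1.54 × 10⁻⁴ s⁻¹
  turnovers, east = 0.0184
  turnovers, west = 0.00101

Take that fraction off the target and east's share becomes 72.47%, while west's becomes 80.0%.

The weak link is the exposure, since target is born during the run and doesn't sit there from the start. In east, the first-order steps give substrate a lifetime of 10.3 s, shorter than the run, and the dimer step takes substrate away besides. Taking that lifetime off the run:

  turnovers, east = 0.0169
  share, east = 72.50%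

West then leads by 7.5 percentage points, wider than the margin, so I commit to west.

The forecast says west, with 72.5% for east and 80% for west, and holds that “dimerisation removes substrate but doesn't change their ratio”.

East ends at 72.5% and west at 80.0%, so the higher share stands in west. At 2.00 min, east holds 0.884% over-reaction product beside 51.3% target and 19.5% side product. Counting that product back as target gives 72.8%, against a branch share of 72.8%. The neighbour flask is the same as east but run at 85 °C. Its branch share comes to 78.8%, and its share of target reads 78.8%.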